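**Numbering used throughout.** Skeleton atoms carry daucane numbers: C1 (quaternary ring-fusion carbon with the methyl group), C2, C3, C4 (OH, isopropyl), C5 (ring-fusion CH), C6 (O-anisoyl), C7, C8 (methyl), C9, C10 (OAc). β is the face of the C1 methyl group, α the opposite face. Compound numbers are those of the steps and the compound list.

## Analysis of the target

Target 20 is a daucane diester: a cyclopentane (C1–C5) trans-fused through the C1–C5 bond to a cycloheptene (C1, C5, C6–C10) that carries the C8=C9 double bond. It has five contiguous stereocentres: quaternary C1 (Me β), C5 (H α), the tertiary carbinol C4 (OH β, iPr α), C6 (anisoate α) and the allylic, neopentyl C10 (acetate α). O6 and O10 lie on the same α-face on either side of the ring-fusion bond, and O10 is trans to the C1 methyl group. O4 and O6 are 1,3-anti, and H5 sits on the more hindered face, syn to the isopropyl group and to C10. Two different esters must be placed on two secondary carbinols next to a free tertiary hydroxyl. C7 lies between C6 and C8=C9, so any C6 ketone would be β,γ-unsaturated and also β to the C4 hydroxyl; it could not be equilibrated safely. The feature the route is built on is this: O, C6, C7, C8(Me), C9 and C10 are the ring atoms of a 4-methyl-3,6-dihydro-2H-pyran if a single oxygen bridges C6 and C10. The remaining atoms (C1–C6, the C1 methyl and the isopropyl group) are the ten carbons of p-menth-1-en-4-ol, with C4 already a stereocentre. The difficulty is to make quaternary C1 and the adjacent C10–O centre together with the seven-membered ring, and then to place H5 and O6 on the hindered α-face.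

## Retrosynthetic reasoning

**C6–O ester.** Target 20 is cut at the anisoate to the diol monoacetate 18 and the acid chloride 19. The tertiary C4–OH needs no protection, so the last step is an acylation of the only secondary hydroxyl.

**C6–O and the O10 acetyl group.** In 18 the C6–O bond is traced back to a C6–Si bond (fluorosilane 17, oxidation with retention). The acetate on O10 is traced back to the Si–O10 bond of the cyclic siloxane 15. Cutting that Si–O bond frees O10 while C6 still carries silicon, so the two secondary oxygens are differentiated by construction and not by a selective acylation.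

**C5–H and C6–Si.** Siloxane 15 is opened to the hydridosilyl ether 14 by removing H from C5 and Si from C6. The forward reaction is an intramolecular hydrosilylation. The tether hangs from the α-oxygen on C10, so H and Si can be delivered only to the α-face of C5=C6. This sets the trans ring fusion and the C6 configuration against the steric bias of the substrate.

**C1–C10 (key disconnection).** The seven-membered carbocycle of 14 is cut at C1–C10 and the C6–O bond is re-formed, which leads to the dihydropyran 11. This cut is chosen because it removes the quaternary centre, the C10 stereocentre and the seven-membered ring at once and leaves a six-membered ether with one stereocentre (C6). The forward step is a ring-expanding [2,3]-sigmatropic shift of the C10 carbanion. It has to transfer the C6 configuration to C1 and C10 and hand the oxygen over from C6 to C10.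

**C8=C9 and O–C10.** Dihydropyran 11 is cut at C8=C9 (ring-closing metathesis of the allyl methallyl ether 10) and at O–C10 (etherification of the carbinol 8 with 9).

**C6–C7.** Carbinol 8 is cut to the enal 5 and the methallyl nucleophile 6. The forward allylboration sets C6 by reagent control; it is the only stereocentre of the route made with a chiral reagent.

**C5=C1, and C–C cleavage of the starting ring.** Enal 5 is the aldol condensation product of the keto aldehyde 4, which comes from oxidative cleavage of the ring double bond of 2, the silyl ether of (S)-terpinen-4-ol 1. The six-membered ring of 1 is contracted to the cyclopentene, and all ten of its carbons and its stereocentre end up in the target.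

## Alternatives that were turned down

**Alternative 1:** the textbook disconnection at C8=C9. Forward key step: ring-closing metathesis of the cyclopentane triene A1, which carries a C6 carbinol with a methallyl arm and a C10 acetate with a vinyl arm. It was turned down because the metathesis builds no stereocentre. C10 would have to come from addition of a vinyl nucleophile to a neopentyl aldehyde on C1, where the two flanking groups (methyl and a ring methylene) give no reliable facial bias. C1, C5, C4, C6 and C10 would be set in separate events with three hydroxyls to be told apart, so the precursor would cost more steps than the ring closure saves.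

**Alternative 2:** disconnection at C6–C7 and C1–C10 as a [3+4] annulation. Forward key step: addition of the lithium enolate of a 4-alkoxybut-3-en-2-one to the acylsilane A2, Brook rearrangement to a cis-divinylcyclopropanediolate and anionic oxy-Cope rearrangement to the cycloheptenone A3. The reaction type is known and would also form both bonds in one flask. It was turned down for three reasons:
- The configuration of the cyclopropane, and with it C1 and C10 relative to C4, is fixed when the carbanion closes onto the ketone. Only the remote C4 centre biases that event, and its sense cannot be predicted.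
- C5 leaves the step as an enol ether carbon. H5 would then have to be put on the hindered α-face by protonation, and the resulting β,γ-unsaturated C6 ketone cannot be equilibrated.
- C8 arrives as a carbonyl that needs triflation and methylation through a β-alkoxy enolate.

**Alternative 3:** one-carbon ring expansion. Forward key step: cyclopropanation of the silyl enol ether of the trans-hydrindanone A4 and oxidative cleavage of the cyclopropane to the cycloheptenone A5, in which C9 is the inserted carbon. It was turned down because A4, with its 4-hydroxy-4-isopropyl pattern, has no short enantioselective entry. In addition, C10 arrives as a ketone: hydride is expected to add anti to the angular methyl group and give the 10β-alcohol, and inversion at a neopentyl allylic centre is not a realistic correction.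

Key step: step 7

**Remark (assumption).** (S)-(+)-Terpinen-4-ol 1 is taken to be available in high enantiomeric purity. With material of lower ee, the minor enantiomer becomes a diastereomer of 8 in the reagent-controlled step 4 and can be removed there.

## Route

Step 1
Reactants: 1 (S)-(+)-terpinen-4-ol
Product: 2 (S)-tert-butyldimethylsilyl ether of terpinen-4-ol
Conditions: TBSOTf, 2,6-lutidine, CH2Cl2, 0 °C → rt
Reagents that add atoms: tert-butyldimethylsilyl triflate, CC(C)(C)[Si](C)(C)OS(=O)(=O)C(F)(F)F
Why: Silylation of a tertiary alcohol with the silyl triflate and a hindered base; the ether blocks retro-aldol and dehydration in steps 2–3 and, being non-coordinating, keeps the later lithiation away from C6; no stereocentre is touched.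

Step 2
Reactants: 2 (S)-tert-butyldimethylsilyl ether of terpinen-4-ol
Product: 4 (S)-3-[(tert-butyldimethylsilyl)oxy]-6-oxo-3-(propan-2-yl)heptanal, via secondary ozonide 3 (not isolated)
Conditions: O3, CH2Cl2, −78 °C; then PPh3, −78 °C → rt
Reagents that add atoms: ozone, [O-][O+]=O
Why: Ozonolysis of the only C=C bond with reductive work-up; this is the C–C cleavage that opens the p-menthene ring and leaves the C4 stereocentre untouched.

Step 3
Reactants: 4 (S)-3-[(tert-butyldimethylsilyl)oxy]-6-oxo-3-(propan-2-yl)heptanal
Product: 5 (R)-5-[(tert-butyldimethylsilyl)oxy]-2-methyl-5-(propan-2-yl)cyclopent-1-ene-1-carbaldehyde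
Conditions: piperidine (0.2 equiv), AcOH (0.2 equiv), toluene, 60 °C
Reagents that add atoms: none
Why: Intramolecular aldol condensation under enamine catalysis: the α-carbon of the aldehyde adds to the methyl ketone in a 5-exo closure and water is lost to the tetrasubstituted enal, as for the analogous keto aldehyde from limonene; the tertiary silyl ether is a poor leaving group in this buffered medium.

Step 4
Reactants: 5 (R)-5-[(tert-butyldimethylsilyl)oxy]-2-methyl-5-(propan-2-yl)cyclopent-1-ene-1-carbaldehyde; 6 (2-methylallyl)magnesium chloride
Product: 8 (S)-1-[(R)-5-(tert-butyldimethylsilyloxy)-2-methyl-5-(propan-2-yl)cyclopent-1-en-1-yl]-3-methylbut-3-en-1-ol, via diisopinocampheylborinate 7 (not isolated)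
Conditions: (−)-Ipc2BOMe (from (+)-α-pinene), 6, Et2O, −78 °C → rt; then 5, −78 °C; then NaOH, H2O2, 0 °C → rt
Reagents that add atoms: none
Why: Reagent-controlled allylboration through a chair transition state; the (+)-α-pinene-derived borane adds to the Si face of the aldehyde, as it does with benzaldehyde and enals, which gives the (S)-carbinol at C6; the C4 centre is remote from the carbonyl.

Step 5
Reactants: 8 (S)-homoallylic alcohol; 9 allyl bromide
Product: 10 allyl ether of 8, (S)-configured at C6
Conditions: NaH, 9, Bu4NI (cat.), THF–DMF, 0 °C → rt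
Reagents that add atoms: none
Why: Williamson etherification of the secondary alkoxide; the tertiary silyl group may shuttle between O4 and O6, but only the secondary alkoxide is alkylated at a useful rate.

Step 6
Reactants: 10 allyl ether of 8
Product: 11 (S)-2-[(R)-5-(tert-butyldimethylsilyloxy)-2-methyl-5-(propan-2-yl)cyclopent-1-en-1-yl]-4-methyl-3,6-dihydro-2H-pyran
Conditions: Grubbs second-generation catalyst (3 mol %), CH2Cl2, 40 °C
Reagents that add atoms: none
Why: Ring-closing metathesis to a six-membered ring with a trisubstituted (necessarily cis) C8=C9 bond; the tetrasubstituted cyclopentene does not take part.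

Step 7
Reactants: 11 (S)-2-cyclopentenyl-4-methyl-3,6-dihydro-2H-pyran
Product: 14 (1S,4R,10R)-4-(tert-butyldimethylsilyloxy)-10-(dimethylsilyloxy)dauca-5,8-diene, via 10-lithio-dihydropyran 12 (not isolated), via lithium cycloheptadienyl alkoxide 13 (not isolated)
Conditions: s-BuLi (1.1 equiv), THF, −78 → −40 °C; then ClSiHMe2, −78 → 0 °C
Reagents that add atoms: chlorodimethylsilane, C[SiH](C)Cl
Why: Proposed new method: s-BuLi removes a C10 proton of 11 (allylic to C8=C9 and α to oxygen; the only other α-oxy allylic proton, C6–H, is tertiary and its anion could not become planar next to the C1 methyl and the C4 silyl ether), and the α-oxyallyllithium 12 undergoes a suprafacial [2,3]-sigmatropic shift across O–C6–C5=C1 that forms C10–C1, breaks C6–O and creates C5=C6, turning the six-membered ether into the seven-membered carbocycle 13. The closest known reaction types are the [2,3]-Wittig rearrangement of bis-allylic ethers (also in its ring-contracting macrocyclic form) and the ring-growing [2,3] shifts of 2-vinyl cyclic sulfonium, ammonium and oxonium ylides; the carbanion version on a 2-alkenyl-3,6-dihydro-2H-pyran with an endocyclic carbanion is not an established method. Mode of closure: the seven-membered ring forms through the five-membered envelope of a [2,3] shift held inside a bicyclo[3.2.1]-like array in which the pyran oxygen bridges C6 and C10 (formally a 7-endo attack of C10 on C1), and the ether ring opens in the same event. C1: C10 arrives on the cyclopentene face that carries the breaking C6–O bond, and since the new C5=C6 bond can only be cis inside the ring (C7 inside, H outside), that face is dictated by the (S) configuration at C6 from step 4; it is the α-face, so the methyl group becomes β. C10: the oxygen stays on the side from which it bridged while C9 stays tied to C7, which places O10 trans to the C1 methyl group (10α); C6 ceases to be a stereocentre and C4 is a spectator. The selectivity needed is [2,3] over the [1,2] and [1,4] shifts known for lithiated dihydropyrans and over a second deprotonation at the doubly allylic C7 of 13; low temperature, about one equivalent of base and the allylic nature of the migrating terminus are what should secure it. The lithium alkoxide is silylated in the flask, which places the Si–H tether for step 8 on O10.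

Step 8
Reactants: 14 (1S,4R,10R)-4-(tert-butyldimethylsilyloxy)-10-(dimethylsilyloxy)dauca-5,8-diene
Product: 15 cyclic siloxane (1-oxa-2-silacyclohexane O10–SiMe2–C6) of 4β-(tert-butyldimethylsilyloxy)dauc-8-ene, 5α-H, 6α-Si, 10α-O
Conditions: Pt2(dvds)3 (Karstedt catalyst, 1 mol %), toluene, 60 °C
Reagents that add atoms: none
Why: Platinum-catalysed intramolecular hydrosilylation of a homoallylic hydridosilyl ether; the tether on O10 sits where the C6–O bond was and reaches only the α-face of C5=C6, so syn addition puts H on C5 and Si on C6, both α, which is the trans ring fusion. The 6-endo mode is expected because 5-exo would make a C–Si bond at the fully substituted C5, and C8=C9 could react only through a C–Si bond at the fully substituted C8.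

Step 9
Reactants: 15 cyclic siloxane
Product: 17 10α-acetoxy-6α-(fluorodimethylsilyl)dauc-8-en-4β-ol, via fluorosilane diol 16 (not isolated)
Conditions: HF·pyridine, pyridine, THF, 0 °C → rt; then Ac2O, DMAP (cat.), pyridine, rt
Reagents that add atoms: hydrogen fluoride (as HF·pyridine), F; acetic anhydride, CC(=O)OC(C)=O
Why: HF cleaves the Si–O10 bond of the oxasilinane to an Si–F/alcohol pair and removes the tertiary silyl ether, while C–Si bonds are inert; the freed secondary C10–OH is then acetylated, the tertiary C4–OH does not react and C6 still carries silicon, which is how O10 and O6 are told apart.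

Step 10
Reactants: 17 10α-acetoxy-6α-(fluorodimethylsilyl)dauc-8-en-4β-ol
Product: 18 10α-acetoxydauc-8-ene-4β,6α-diol
Conditions: KF, 30 % H2O2, DMF, rt → 40 °C
Reagents that add atoms: hydrogen peroxide, OO
Why: Tamao oxidation of the fluorosilane under fluoride activation without added base; the C–Si bond becomes C–O with retention, so O6 is α, and the near-neutral medium should spare the acetate.

Step 11
Reactants: 18 10α-acetoxydauc-8-ene-4β,6α-diol; 19 4-methoxybenzoyl chloride
Product: 20 (1S,4R,5S,6S,10R)-10α-acetoxy-6α-(4-methoxybenzoyloxy)dauc-8-en-4β-ol (target)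
Conditions: 19, DMAP, Et3N, CH2Cl2, rt → 40 °C
Reagents that add atoms: none
Why: DMAP-catalysed acylation of the only secondary hydroxyl; the tertiary C4–OH does not react under these conditions.

## Compound list

1 | (S)-(+)-terpinen-4-ol, (1S)-4-methyl-1-(propan-2-yl)cyclohex-3-en-1-ol | CC1=CC[C@](O)(C(C)C)CC1 | starting material
2 | (S)-tert-butyldimethylsilyl ether of terpinen-4-ol | CC1=CC[C@](O[Si](C)(C)C(C)(C)C)(C(C)C)CC1 | intermediate
3 | secondary ozonide (1,2,4-trioxolane) of 2, mixture at the two trioxolane carbons | CC12CC[C@@](O[Si](C)(C)C(C)(C)C)(C(C)C)CC(OO1)O2 | intermediate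
4 | (S)-3-[(tert-butyldimethylsilyl)oxy]-6-oxo-3-(propan-2-yl)heptanal | CC(=O)CC[C@@](O[Si](C)(C)C(C)(C)C)(C(C)C)CC=O | intermediate
5 | (R)-5-[(tert-butyldimethylsilyl)oxy]-2-methyl-5-(propan-2-yl)cyclopent-1-ene-1-carbaldehyde | CC1=C(C=O)[C@](O[Si](C)(C)C(C)(C)C)(C(C)C)CC1 | intermediate
6 | (2-methylallyl)magnesium chloride | CC(=C)C[Mg]Cl | starting material
7 | bis(isopinocampheyl)borinate of 8 | CC1=C([C@@H](OB([C@@H]2C[C@@H]3C[C@@H](C3(C)C)[C@H]2C)[C@@H]2C[C@@H]3C[C@@H](C3(C)C)[C@H]2C)CC(C)=C)[C@](O[Si](C)(C)C(C)(C)C)(C(C)C)CC1 | intermediate
8 | (S)-1-[(R)-5-(tert-butyldimethylsilyloxy)-2-methyl-5-(propan-2-yl)cyclopent-1-en-1-yl]-3-methylbut-3-en-1-ol | CC1=C([C@@H](O)CC(C)=C)[C@](O[Si](C)(C)C(C)(C)C)(C(C)C)CC1 | intermediate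
9 | allyl bromide | C=CCBr | starting material
10 | allyl ether of 8, (S) at C6 | CC1=C([C@@H](OCC=C)CC(C)=C)[C@](O[Si](C)(C)C(C)(C)C)(C(C)C)CC1 | intermediate
11 | (S)-2-[(R)-5-(tert-butyldimethylsilyloxy)-2-methyl-5-(propan-2-yl)cyclopent-1-en-1-yl]-4-methyl-3,6-dihydro-2H-pyran | CC1=C([C@@H]2CC(C)=CCO2)[C@](O[Si](C)(C)C(C)(C)C)(C(C)C)CC1 | intermediate
12 | 10-lithio derivative of 11 (lithium on pyran C6 = C10), configuration at C10 not fixed | CC1=C([C@@H]2CC(C)=CC([Li])O2)[C@](O[Si](C)(C)C(C)(C)C)(C(C)C)CC1 | intermediate
13 | lithium (1S,4R,10R)-4-(tert-butyldimethylsilyloxy)dauca-5,8-dien-10-olate | C1C(C)=C[C@@H](O[Li])[C@@]2(C)CC[C@@](O[Si](C)(C)C(C)(C)C)(C(C)C)C2=C1 | intermediate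
14 | (1S,4R,10R)-4-(tert-butyldimethylsilyloxy)-10-(dimethylsilyloxy)dauca-5,8-diene | C1C(C)=C[C@@H](O[SiH](C)C)[C@@]2(C)CC[C@@](O[Si](C)(C)C(C)(C)C)(C(C)C)C2=C1 | intermediate
15 | cyclic siloxane O10–SiMe2–C6 of 4β-(tert-butyldimethylsilyloxy)dauc-8-ene (5α-H, 6α-Si, 10α-O) | C[Si]1(C)O[C@@H]2C=C(C)C[C@H]1[C@@H]3[C@]2(C)CC[C@@]3(O[Si](C)(C)C(C)(C)C)C(C)C | intermediate
16 | 6α-(fluorodimethylsilyl)dauc-8-ene-4β,10α-diol | C[Si](C)(F)[C@H]2CC(C)=C[C@@H](O)[C@@]3(C)CC[C@@](O)(C(C)C)[C@H]23 | intermediate
17 | 10α-acetoxy-6α-(fluorodimethylsilyl)dauc-8-en-4β-ol | C[Si](C)(F)[C@H]2CC(C)=C[C@@H](OC(C)=O)[C@@]3(C)CC[C@@](O)(C(C)C)[C@H]23 | intermediate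
18 | 10α-acetoxydauc-8-ene-4β,6α-diol | O[C@H]2CC(C)=C[C@@H](OC(C)=O)[C@@]3(C)CC[C@@](O)(C(C)C)[C@H]23 | intermediate
19 | 4-methoxybenzoyl chloride | COc1ccc(C(Cl)=O)cc1 | starting material
20 | (1S,4R,5S,6S,10R)-10α-acetoxy-6α-(4-methoxybenzoyloxy)dauc-8-en-4β-ol | COc1ccc(C(=O)O[C@H]2CC(C)=C[C@@H](OC(C)=O)[C@@]3(C)CC[C@@](O)(C(C)C)[C@H]23)cc1 | target

## Step count and least certain steps

Total step count: 11. Longest linear sequence: 11 steps (from 1; compounds 6, 9 and 19 are bought).

**Step 7 (key step, proposed new method).** The concerted [2,3] shift may lose to homolytic [1,2] or [1,4] migration, because the accepting terminus C1 is fully substituted and its methyl group has to lie on the inside of the transition state. A radical-pair pathway would also erode the transfer of chirality from C6, and excess base could deprotonate the doubly allylic C7 of the product. The fallback uses known chemistry, sets out from 5 and comes back at 14: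
- Still–Gennari olefination of 5 with ethyl 2-[bis(2,2,2-trifluoroethoxy)phosphoryl]propanoate (KHMDS, 18-crown-6) should give the ethyl (Z)-dienoate F1.
- DIBAL reduction gives the (Z)-allylic alcohol F2.
- Asymmetric Simmons–Smith cyclopropanation with Zn(CH2I)2 and the (4R,5R)-dioxaborolane ligand (Charette conditions, facial sense taken from cinnamyl alcohol) gives the cyclopropylmethanol F3.
- Dess–Martin oxidation gives the aldehyde F4.
- Boron-Wittig olefination with bis(pinacolato)borylmethane and LiTMP gives the (E)-alkenylboronate F5, a cis-divinylcyclopropane.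
- Heating F5 in toluene should trigger the Cope rearrangement through the boat transition state to the allylic boronate F6. The cyclopropane configuration then fixes the α-face attack on C1, and the (E) geometry places boron on C10 trans to the methyl group.
- Perborate oxidation with retention gives the dienol F7, and silylation with ClSiHMe2/Et3N gives 14.

**Step 8.** The hydrosilylation may take the wrong regiochemical course (Si to C5 or to C8), and platinum hydride may move the skipped diene into conjugation before addition. The fallback sets out from 14 and comes back at 18: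
- Methanolysis (K2CO3, MeOH) removes the dimethylsilyl group and gives the dienol F7.
- Ac2O/DMAP/pyridine gives the 10-acetate F8.
- Intermolecular, reagent-controlled hydroboration with monoisopinocampheylborane from (+)-α-pinene, followed by perborate, gives the 6α-alcohol F9. The enantiomer is chosen by analogy with 1-methylcycloalkenes so that it attacks the α-face; the substrate's own bias is expected to favour the β-face, so this is a mismatched case.
- HF·pyridine removes the tertiary silyl ether and gives 18.

**Step 5.** Under the basic conditions the silyl group may migrate from O4 to O6, and alkylation may then occur at the wrong oxygen. The fallback avoids a free alkoxide next to the silyl ether; it sets out from 8 and comes back at 11: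
- Acryloyl chloride/Et3N/DMAP gives the acrylate F10.
- Ring-closing metathesis (Grubbs second-generation catalyst) gives the unsaturated δ-lactone F11.
- DIBAL in excess reduces it to the (Z)-allylic diol F12.
- Mitsunobu cyclodehydration (PPh3, DIAD), with displacement at the primary allylic carbon, closes the dihydropyran 11 with the C6 configuration unchanged.

**Step 4.** The hindered, electron-rich enal may react with poor facial selectivity if the reagent and the C4 centre are mismatched. The fallback sets out from 5 and comes back at 8:
- Addition of 6 without a chiral controller gives 8 together with its C6 epimer F13.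
- Dess–Martin oxidation of the mixture gives the methallyl ketone F14.
- Corey–Bakshi–Shibata reduction with the (R)-oxazaborolidine and catecholborane, with the cyclopentenyl group as the large substituent, should return 8.

## Further compounds

F1 | step 7 | ethyl (Z)-2-methyl-3-[(R)-5-(tert-butyldimethylsilyloxy)-2-methyl-5-(propan-2-yl)cyclopent-1-en-1-yl]prop-2-enoate | CCOC(=O)/C(C)=C\C1=C(C)CC[C@@]1(O[Si](C)(C)C(C)(C)C)C(C)C
F2 | step 7 | (Z)-2-methyl-3-[(R)-5-(tert-butyldimethylsilyloxy)-2-methyl-5-(propan-2-yl)cyclopent-1-en-1-yl]prop-2-en-1-ol | OC/C(C)=C\C1=C(C)CC[C@@]1(O[Si](C)(C)C(C)(C)C)C(C)C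
F3 | step 7 | cis-[1-methyl-2-(cyclopentenyl)cyclopropyl]methanol (hydroxymethyl and cyclopentenyl cis) | OC[C@@]1(C)C[C@H]1C2=C(C)CC[C@@]2(O[Si](C)(C)C(C)(C)C)C(C)C
F4 | step 7 | cis-1-methyl-2-(cyclopentenyl)cyclopropane-1-carbaldehyde | O=C[C@@]1(C)C[C@H]1C2=C(C)CC[C@@]2(O[Si](C)(C)C(C)(C)C)C(C)C
F5 | step 7 | cis-divinylcyclopropane (E)-alkenyl pinacol boronate | CC1(C)OB(/C=C/[C@@]2(C)C[C@H]2C3=C(C)CC[C@@]3(O[Si](C)(C)C(C)(C)C)C(C)C)OC1(C)C
F6 | step 7 | (1R,4R,10R)-4-(tert-butyldimethylsilyloxy)dauca-5,8-dien-10-yl pinacol boronate (10α-B) | C1C(C)=C[C@@H](B3OC(C)(C)C(C)(C)O3)[C@@]2(C)CC[C@@](O[Si](C)(C)C(C)(C)C)(C(C)C)C2=C1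
F7 | step 7 | (1S,4R,10R)-4-(tert-butyldimethylsilyloxy)dauca-5,8-dien-10-ol | C1C(C)=C[C@@H](O)[C@@]2(C)CC[C@@](O[Si](C)(C)C(C)(C)C)(C(C)C)C2=C1
F8 | step 8 | (1S,4R,10R)-10-acetoxy-4-(tert-butyldimethylsilyloxy)dauca-5,8-diene | C1C(C)=C[C@@H](OC(C)=O)[C@@]2(C)CC[C@@](O[Si](C)(C)C(C)(C)C)(C(C)C)C2=C1
F9 | step 8 | 10α-acetoxy-4β-(tert-butyldimethylsilyloxy)dauc-8-en-6α-ol | O[C@H]2CC(C)=C[C@@H](OC(C)=O)[C@@]3(C)CC[C@@](O[Si](C)(C)C(C)(C)C)(C(C)C)[C@H]23
F10 | step 5 | acrylate of 8 | CC1=C([C@@H](OC(=O)C=C)CC(C)=C)[C@](O[Si](C)(C)C(C)(C)C)(C(C)C)CC1
F11 | step 5 | (S)-6-[(R)-cyclopentenyl]-4-methyl-5,6-dihydro-2H-pyran-2-one | CC1=C([C@@H]2CC(C)=CC(=O)O2)[C@](O[Si](C)(C)C(C)(C)C)(C(C)C)CC1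
F12 | step 5 | (S,Z)-1-[(R)-cyclopentenyl]-3-methylpent-3-ene-1,5-diol | CC1=C([C@@H](O)C/C(C)=C\CO)[C@](O[Si](C)(C)C(C)(C)C)(C(C)C)CC1
F13 | step 4 | C6 epimer of 8, (R)-carbinol | CC1=C([C@H](O)CC(C)=C)[C@](O[Si](C)(C)C(C)(C)C)(C(C)C)CC1
F14 | step 4 | 1-[(R)-5-(tert-butyldimethylsilyloxy)-2-methyl-5-(propan-2-yl)cyclopent-1-en-1-yl]-3-methylbut-3-en-1-one | CC1=C(C(=O)CC(C)=C)[C@](O[Si](C)(C)C(C)(C)C)(C(C)C)CC1
A1 | alternative 1 | metathesis precursor: cyclopentane with C6 carbinol–methallyl arm and C10 acetate–vinyl arm | O[C@@H](CC(C)=C)[C@H]1[C@](O)(C(C)C)CC[C@]1(C)[C@H](OC(C)=O)C=C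
A2 | alternative 2 | tert-butyldimethylsilyl acylsilane of the cyclopentenyl unit | CC1=C(C(=O)[Si](C)(C)C(C)(C)C)[C@](O[Si](C)(C)C(C)(C)C)(C(C)C)CC1
A3 | alternative 2 | [3+4] product: C6 silyl enol ether, C8 ketone, 10α-(4-methoxybenzyloxy) | O=C1CC(O[Si](C)(C)C(C)(C)C)=C2[C@](C)(CC[C@@]2(O[Si](C)(C)C(C)(C)C)C(C)C)[C@H](OCc3ccc(OC)cc3)C1
A4 | alternative 3 | trans-hydrindanone lacking C9 (C10 ketone, C8 methyl, 6α-anisoate, 4β-OH) | CC1C[C@H](OC(=O)c2ccc(OC)cc2)[C@H]3[C@](O)(C(C)C)CC[C@]3(C)C1=O
A5 | alternative 3 | ring-expanded C10 enone | COc1ccc(C(=O)O[C@H]2CC(C)=CC(=O)[C@@]3(C)CC[C@@](O)(C(C)C)[C@H]23)cc1
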